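The target is cut at its allyl–arene junction: the bond from benzylic C1' (the CH2 on C3 of the quinone ring) to C2', together with the methyl on C3'. Because C2'=C3'(CH3) is an E-trisubstituted olefin flanking a benzylic carbon, one flask can build it from a terminal alkyne: Cp2ZrCl2-catalysed syn methylalumination sets the C3' methyl and an E-alkenylalane, which zerovalent nickel joins to chloromethylated menadiol dimethyl ether. The precursor is the (7'R) C38 hexaenyne, assembled from (S)-citronellol (C5'–C12', source of the stereocentre) and geranyl and farnesyl phenyl sulfones by two allylic sulfone alkylations, one global desulfonylation and a propargylation. Oxidative demethylation then unveils the naphthoquinone.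

Key step: step 16

Assumption: primed locants count the side chain from the benzylic CH2 (C1'); geranyl bromide and (2E,6E)-farnesyl bromide are taken as catalogue compounds of E configuration; the sulfone-bearing carbons C13' and C21' form as epimer mixtures, which is immaterial because both sulfonyl groups leave in step 10; the descriptor at C7' changes from S (compounds 1–15) to R (from 16 on) only through CIP ranking, no bond at that carbon being touched.

Step 1
Reactants: 1 (S)-citronellol
Product: 2 (S)-citronellyl tert-butyldiphenylsilyl ether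
Conditions: TBDPSCl, imidazole, DMF, 0 °C to rt
Reagents that add atoms: tert-butyl(chloro)diphenylsilane, CC(C)(C)[Si](Cl)(c1ccccc1)c1ccccc1
Why: Imidazole-promoted silylation of the primary alcohol gives a silyl ether that should withstand organolithium bases, hydride and mild acid up to step 11, and the stereocentre is not involved.

Step 2
Reactants: 2 (S)-citronellyl tert-butyldiphenylsilyl ether
Product: 3 (2E,6S)-8-[(tert-butyldiphenylsilyl)oxy]-2,6-dimethyloct-2-en-1-ol
Conditions: SeO2 (cat.), t-BuOOH, salicylic acid (cat.), CH2Cl2, 0 °C to rt; then NaBH4, MeOH, 0 °C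
Reagents that add atoms: tert-butyl hydroperoxide, CC(C)(C)OO; selenium dioxide, O=[Se]=O (catalytic oxygen carrier)
Why: Riley allylic oxidation (ene reaction, then [2,3]-sigmatropic shift) hydroxylates the E-methyl of the isopropylidene end, which fixes the E geometry of the future C10'=C11' bond, and the borohydride quench returns any over-oxidised enal to 3.

Step 3
Reactants: 3 (2E,6S)-8-[(tert-butyldiphenylsilyl)oxy]-2,6-dimethyloct-2-en-1-ol
Product: 4 {[(3S,6E)-8-bromo-3,7-dimethyloct-6-en-1-yl]oxy}(tert-butyl)diphenylsilane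
Conditions: CBr4, PPh3, CH2Cl2, 0 °C
Reagents that add atoms: carbon tetrabromide, BrC(Br)(Br)Br
Why: The Appel reaction replaces the primary allylic hydroxyl by bromide through SN2 displacement under neutral conditions, without allylic shift and without loss of the silyl ether.

Step 4
Reactants: 5 geranyl bromide
Product: 6 geranyl phenyl sulfone, {[(2E)-3,7-dimethylocta-2,6-dien-1-yl]sulfonyl}benzene
Conditions: PhSO2Na, DMF, rt
Reagents that add atoms: sodium benzenesulfinate, [Na+].[O-]S(=O)c1ccccc1
Why: S-alkylation of the sulfinate anion by SN2 at the primary allylic bromide should give the allylic sulfone with the E olefin intact.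

Step 5
Reactants: 6 geranyl phenyl sulfone
Product: 7 (2E,6E)-2,6-dimethyl-8-(phenylsulfonyl)octa-2,6-dien-1-ol
Conditions: SeO2 (cat.), t-BuOOH, salicylic acid (cat.), CH2Cl2, 0 °C to rt; then NaBH4, MeOH, 0 °C
Reagents that add atoms: tert-butyl hydroperoxide, CC(C)(C)OO; selenium dioxide, O=[Se]=O (catalytic oxygen carrier)
Why: Riley allylic oxidation should again pick the E-methyl of the electron-rich terminal olefin, because the other double bond is deactivated by the neighbouring sulfonylmethyl group.

Step 6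
Reactants: 7 (2E,6E)-2,6-dimethyl-8-(phenylsulfonyl)octa-2,6-dien-1-ol; 4 {[(3S,6E)-8-bromo-3,7-dimethyloct-6-en-1-yl]oxy}(tert-butyl)diphenylsilane
Product: 8 (2E,6E,10E,14S)-16-[(tert-butyldiphenylsilyl)oxy]-2,6,10,14-tetramethyl-8-(phenylsulfonyl)hexadeca-2,6,10-trien-1-ol (epimers at C8)
Conditions: 7, n-BuLi (2.2 equiv), THF/DMPU, −78 °C; then 4, −78 to −30 °C
Reagents that add atoms: none
Why: In this Biellmann-type alkylation of an α-sulfonyl allyl carbanion, the alkoxide–carbanion dianion should react only at carbon, by SN2 at the primary allylic bromide, so that C12'–C13' forms head to tail with all olefin geometries kept.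

Step 7
Reactants: 8 (2E,6E,10E,14S)-16-[(tert-butyldiphenylsilyl)oxy]-2,6,10,14-tetramethyl-8-(phenylsulfonyl)hexadeca-2,6,10-trien-1-ol
Product: 9 tert-butyl{[(3S,6E,10E,14E)-16-bromo-3,7,11,15-tetramethyl-9-(phenylsulfonyl)hexadeca-6,10,14-trien-1-yl]oxy}diphenylsilane
Conditions: CBr4, PPh3, CH2Cl2, 0 °C
Reagents that add atoms: carbon tetrabromide, BrC(Br)(Br)Br
Why: The Appel reaction converts the primary allylic alcohol into the bromide by SN2 displacement while sulfone and silyl ether stay inert.

Step 8
Reactants: 10 (2E,6E)-farnesyl bromide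
Product: 11 (2E,6E)-farnesyl phenyl sulfone, {[(2E,6E)-3,7,11-trimethyldodeca-2,6,10-trien-1-yl]sulfonyl}benzene
Conditions: PhSO2Na, DMF, rt
Reagents that add atoms: sodium benzenesulfinate, [Na+].[O-]S(=O)c1ccccc1
Why: Sulfinate S-alkylation by SN2 at the primary allylic bromide, as in step 4.

Step 9
Reactants: 11 (2E,6E)-farnesyl phenyl sulfone; 9 tert-butyl{[(3S,6E,10E,14E)-16-bromo-3,7,11,15-tetramethyl-9-(phenylsulfonyl)hexadeca-6,10,14-trien-1-yl]oxy}diphenylsilane
Product: 12 tert-butyl{[(3S,6E,10E,14E,18E,22E)-3,7,11,15,19,23,27-heptamethyl-9,17-bis(phenylsulfonyl)octacosa-6,10,14,18,22,26-hexaen-1-yl]oxy}diphenylsilane (epimers at C9 and C17)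
Conditions: 11 (1.3 equiv), n-BuLi, THF/DMPU, −78 °C; then 9, −78 to −30 °C
Reagents that add atoms: none
Why: A second Biellmann-type allylic sulfone alkylation forms C20'–C21'; the primary sulfonyl carbanion of 11 is a weaker base than the anion that would arise from the more substituted C–H next to the sulfone in 9, so proton transfer should not compete with SN2 at the allylic bromide.

Step 10
Reactants: 12 tert-butyl{[(3S,6E,10E,14E,18E,22E)-3,7,11,15,19,23,27-heptamethyl-9,17-bis(phenylsulfonyl)octacosa-6,10,14,18,22,26-hexaen-1-yl]oxy}diphenylsilane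
Product: 13 tert-butyl{[(3S,6E,10E,14E,18E,22E)-3,7,11,15,19,23,27-heptamethyloctacosa-6,10,14,18,22,26-hexaen-1-yl]oxy}diphenylsilane
Conditions: PdCl2(dppp) (10 mol%), LiEt3BH (5 equiv), THF, 0 °C
Reagents that add atoms: none
Why: In this palladium-catalysed hydride reduction of allylic sulfones, zerovalent palladium ionises each allylic C–S bond to a π-allyl complex and hydride should enter at the less substituted terminus, so both E-trisubstituted olefins stay in place and both epimeric centres vanish in one operation.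

Step 11
Reactants: 13 tert-butyl{[(3S,6E,10E,14E,18E,22E)-3,7,11,15,19,23,27-heptamethyloctacosa-6,10,14,18,22,26-hexaen-1-yl]oxy}diphenylsilane
Product: 14 (3S,6E,10E,14E,18E,22E)-3,7,11,15,19,23,27-heptamethyloctacosa-6,10,14,18,22,26-hexaen-1-ol
Conditions: Bu4NF, THF, rt
Reagents that add atoms: none
Why: Fluoride-mediated desilylation, driven by the strength of the Si–F bond, frees the primary alcohol without touching the olefins.

Step 12
Reactants: 14 (3S,6E,10E,14E,18E,22E)-3,7,11,15,19,23,27-heptamethyloctacosa-6,10,14,18,22,26-hexaen-1-ol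
Product: 15 (3S,6E,10E,14E,18E,22E)-1-iodo-3,7,11,15,19,23,27-heptamethyloctacosa-6,10,14,18,22,26-hexaene
Conditions: PPh3, imidazole, I2, CH2Cl2, 0 °C; then 14, 0 °C to rt
Reagents that add atoms: iodine, II
Why: In the Garegg–Samuelsson (Appel-type) iodination the preformed iodophosphonium salt consumes the I2 before the polyene is added, and SN2 at the primary carbon leaves the remote stereocentre alone.

Step 13
Reactants: 15 (3S,6E,10E,14E,18E,22E)-1-iodo-3,7,11,15,19,23,27-heptamethyloctacosa-6,10,14,18,22,26-hexaene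
Product: 17 (6R,9E,13E,17E,21E,25E)-6,10,14,18,22,26,30-heptamethylhentriaconta-9,13,17,21,25,29-hexaen-1-yne, via silylalkyne 16 (not isolated)
Conditions: 1-(trimethylsilyl)propyne, n-BuLi, THF, −78 to −20 °C; then 15, −78 °C to rt; then MeOH, K2CO3, rt
Reagents that add atoms: 1-(trimethylsilyl)propyne, CC#C[Si](C)(C)C
Why: Alkylation of lithiated 1-(trimethylsilyl)propyne by SN2 at the primary iodide should occur at the propargylic terminus (the silyl group blocks the alkyne carbon and disfavours the allene), adding C2'–C4', and methanolic carbonate then cleaves the alkynyl C–Si bond in the same flask.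

Step 14
Reactants: 18 menadione
Product: 20 1,4-dimethoxy-2-methylnaphthalene, via menadiol 19 (not isolated)
Conditions: Na2S2O4, Bu4NBr (cat.), THF/H2O, rt; then KOH (aq), Me2SO4, rt
Reagents that add atoms: dimethyl sulfate, COS(=O)(=O)OC
Why: Reductive methylation: dithionite reduces the quinone to the hydroquinone, whose phenoxides undergo Williamson O-methylation under phase transfer before air can re-oxidise them.

Step 15
Reactants: 20 1,4-dimethoxy-2-methylnaphthalene
Product: 21 2-(chloromethyl)-1,4-dimethoxy-3-methylnaphthalene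
Conditions: (CH2O)n, HCl (gas), conc. HCl/AcOH, 50 °C
Reagents that add atoms: formaldehyde (as paraformaldehyde), C=O; hydrogen chloride, Cl
Why: Blanc chloromethylation (electrophilic aromatic substitution) should attack the only free position of the electron-rich dimethoxy ring, C3, and the benzylic alcohol is converted to the chloride by HCl.

Step 16
Reactants: 17 (6R,9E,13E,17E,21E,25E)-6,10,14,18,22,26,30-heptamethylhentriaconta-9,13,17,21,25,29-hexaen-1-yne; 21 2-(chloromethyl)-1,4-dimethoxy-3-methylnaphthalene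
Product: 23 2-[(2E,7R,10E,14E,18E,22E,26E)-3,7,11,15,19,23,27,31-octamethyldotriaconta-2,10,14,18,22,26,30-heptaen-1-yl]-1,4-dimethoxy-3-methylnaphthalene, via E-alkenylalane 22 (not isolated)
Conditions: Me3Al (2 equiv), Cp2ZrCl2 (0.25 equiv), ClCH2CH2Cl, 0 °C to rt; volatiles and excess Me3Al removed in vacuo, hexane then THF; 21 (0.9 equiv), NiCl2(PPh3)2 (5 mol%)/n-BuLi (10 mol%) giving zerovalent nickel, THF, 0 °C to rt
Reagents that add atoms: trimethylaluminium, C[Al](C)C
Why: This is a Negishi carboalumination followed by a nickel-catalysed sp2–sp3 cross-coupling, a pairing established for attaching prenyl-type chains to chloromethylated hydroquinone ethers. A methylzirconocene species formed from Cp2ZrCl2 and Me3Al adds CH3 and metal syn across the C2'≡C3' triple bond with methyl on the internal carbon C3', and exchange to aluminium gives E-alkenylalane 22. Zerovalent nickel inserts into the benzylic C–Cl bond of 21, takes over the alkenyl group from aluminium and reductively eliminates to form C1'–C2' with retention of olefin geometry. No ring is closed and no stereocentre is made; the remote C7' centre is not touched. The selectivities needed are methyl placement on C3' and E geometry at C2'=C3', both secured by syn addition with the metal at the unhindered terminal carbon, and chemoselectivity, secured because the six isolated trisubstituted olefins do not carbometallate. Bonding at the benzylic sp3 carbon instead of an allylic one excludes allylic transposition, and stripping excess Me3Al before the coupling should suppress methyl transfer to 21.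

Step 17
Reactants: 23 2-[(2E,7R,10E,14E,18E,22E,26E)-3,7,11,15,19,23,27,31-octamethyldotriaconta-2,10,14,18,22,26,30-heptaen-1-yl]-1,4-dimethoxy-3-methylnaphthalene
Product: 24 2-methyl-3-[(2E,7R,10E,14E,18E,22E,26E)-3,7,11,15,19,23,27,31-octamethyldotriaconta-2,10,14,18,22,26,30-heptaen-1-yl]naphthalene-1,4-dione
Conditions: (NH4)2Ce(NO3)6 (2.5 equiv), MeCN/CH2Cl2/H2O, 0 °C
Reagents that add atoms: water, O
Why: Oxidative demethylation by tetravalent cerium (single-electron oxidation of the electron-rich arene, attack of water at the two ipso carbons, loss of methanol) should give the quinone within minutes at 0 °C, conditions that isolated trisubstituted olefins and the C7' centre tolerate.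

Compound list
1 | (S)-citronellol, (3S)-3,7-dimethyloct-6-en-1-ol | CC(C)=CCC[C@H](C)CCO | starting material
2 | (S)-citronellyl tert-butyldiphenylsilyl ether, tert-butyl{[(3S)-3,7-dimethyloct-6-en-1-yl]oxy}diphenylsilane | CC(C)=CCC[C@H](C)CCO[Si](c1ccccc1)(c1ccccc1)C(C)(C)C | intermediate
3 | (2E,6S)-8-[(tert-butyldiphenylsilyl)oxy]-2,6-dimethyloct-2-en-1-ol | OC/C(C)=C/CC[C@H](C)CCO[Si](c1ccccc1)(c1ccccc1)C(C)(C)C | intermediate
4 | {[(3S,6E)-8-bromo-3,7-dimethyloct-6-en-1-yl]oxy}(tert-butyl)diphenylsilane | BrC/C(C)=C/CC[C@H](C)CCO[Si](c1ccccc1)(c1ccccc1)C(C)(C)C | intermediate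
5 | geranyl bromide, (2E)-1-bromo-3,7-dimethylocta-2,6-diene | CC(C)=CCC/C(C)=C/CBr | starting material
6 | geranyl phenyl sulfone | CC(C)=CCC/C(C)=C/CS(=O)(=O)c1ccccc1 | intermediate
7 | (2E,6E)-2,6-dimethyl-8-(phenylsulfonyl)octa-2,6-dien-1-ol | OC/C(C)=C/CC/C(C)=C/CS(=O)(=O)c1ccccc1 | intermediate
8 | (2E,6E,10E,14S)-16-[(tert-butyldiphenylsilyl)oxy]-2,6,10,14-tetramethyl-8-(phenylsulfonyl)hexadeca-2,6,10-trien-1-ol, epimers at the sulfone carbon | OC/C(C)=C/CC/C(C)=C/C(S(=O)(=O)c1ccccc1)C/C(C)=C/CC[C@H](C)CCO[Si](c1ccccc1)(c1ccccc1)C(C)(C)C | intermediate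
9 | tert-butyl{[(3S,6E,10E,14E)-16-bromo-3,7,11,15-tetramethyl-9-(phenylsulfonyl)hexadeca-6,10,14-trien-1-yl]oxy}diphenylsilane, epimers at the sulfone carbon | BrC/C(C)=C/CC/C(C)=C/C(S(=O)(=O)c1ccccc1)C/C(C)=C/CC[C@H](C)CCO[Si](c1ccccc1)(c1ccccc1)C(C)(C)C | intermediate
10 | (2E,6E)-farnesyl bromide, (2E,6E)-1-bromo-3,7,11-trimethyldodeca-2,6,10-triene | CC(C)=CCC/C(C)=C/CC/C(C)=C/CBr | starting material
11 | (2E,6E)-farnesyl phenyl sulfone | CC(C)=CCC/C(C)=C/CC/C(C)=C/CS(=O)(=O)c1ccccc1 | intermediate
12 | tert-butyl{[(3S,6E,10E,14E,18E,22E)-3,7,11,15,19,23,27-heptamethyl-9,17-bis(phenylsulfonyl)octacosa-6,10,14,18,22,26-hexaen-1-yl]oxy}diphenylsilane, epimers at both sulfone carbons | CC(C)=CCC/C(C)=C/CC/C(C)=C/C(S(=O)(=O)c1ccccc1)C/C(C)=C/CC/C(C)=C/C(S(=O)(=O)c1ccccc1)C/C(C)=C/CC[C@H](C)CCO[Si](c1ccccc1)(c1ccccc1)C(C)(C)C | intermediate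
13 | tert-butyl{[(3S,6E,10E,14E,18E,22E)-3,7,11,15,19,23,27-heptamethyloctacosa-6,10,14,18,22,26-hexaen-1-yl]oxy}diphenylsilane | CC(C)=CCC/C(C)=C/CC/C(C)=C/CC/C(C)=C/CC/C(C)=C/CC/C(C)=C/CC[C@H](C)CCO[Si](c1ccccc1)(c1ccccc1)C(C)(C)C | intermediate
14 | (3S,6E,10E,14E,18E,22E)-3,7,11,15,19,23,27-heptamethyloctacosa-6,10,14,18,22,26-hexaen-1-ol | CC(C)=CCC/C(C)=C/CC/C(C)=C/CC/C(C)=C/CC/C(C)=C/CC/C(C)=C/CC[C@H](C)CCO | intermediate
15 | (3S,6E,10E,14E,18E,22E)-1-iodo-3,7,11,15,19,23,27-heptamethyloctacosa-6,10,14,18,22,26-hexaene | CC(C)=CCC/C(C)=C/CC/C(C)=C/CC/C(C)=C/CC/C(C)=C/CC/C(C)=C/CC[C@H](C)CCI | intermediate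
16 | trimethyl[(6R,9E,13E,17E,21E,25E)-6,10,14,18,22,26,30-heptamethylhentriaconta-9,13,17,21,25,29-hexaen-1-yn-1-yl]silane (not isolated) | CC(C)=CCC/C(C)=C/CC/C(C)=C/CC/C(C)=C/CC/C(C)=C/CC/C(C)=C/CC[C@H](C)CCCC#C[Si](C)(C)C | intermediate
17 | (6R,9E,13E,17E,21E,25E)-6,10,14,18,22,26,30-heptamethylhentriaconta-9,13,17,21,25,29-hexaen-1-yne, the C38 terminal alkyne | CC(C)=CCC/C(C)=C/CC/C(C)=C/CC/C(C)=C/CC/C(C)=C/CC/C(C)=C/CC[C@H](C)CCCC#C | intermediate
18 | menadione, 2-methylnaphthalene-1,4-dione | CC1=CC(=O)c2ccccc2C1=O | starting material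
19 | menadiol, 2-methylnaphthalene-1,4-diol (not isolated) | Cc1cc(O)c2ccccc2c1O | intermediate
20 | 1,4-dimethoxy-2-methylnaphthalene | COc1cc(C)c(OC)c2ccccc12 | intermediate
21 | 2-(chloromethyl)-1,4-dimethoxy-3-methylnaphthalene | ClCc1c(C)c(OC)c2ccccc2c1OC | intermediate
22 | dimethyl[(1E,6R,9E,13E,17E,21E,25E)-2,6,10,14,18,22,26,30-octamethylhentriaconta-1,9,13,17,21,25,29-heptaen-1-yl]alumane, the E-alkenylalane (not isolated) | CC(C)=CCC/C(C)=C/CC/C(C)=C/CC/C(C)=C/CC/C(C)=C/CC/C(C)=C/CC[C@H](C)CCC/C(C)=C/[Al](C)C | intermediate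
23 | 2-[(2E,7R,10E,14E,18E,22E,26E)-3,7,11,15,19,23,27,31-octamethyldotriaconta-2,10,14,18,22,26,30-heptaen-1-yl]-1,4-dimethoxy-3-methylnaphthalene | CC(C)=CCC/C(C)=C/CC/C(C)=C/CC/C(C)=C/CC/C(C)=C/CC/C(C)=C/CC[C@H](C)CCC/C(C)=C/Cc1c(C)c(OC)c2ccccc2c1OC | intermediate
24 | 2-methyl-3-[(2E,7R,10E,14E,18E,22E,26E)-3,7,11,15,19,23,27,31-octamethyldotriaconta-2,10,14,18,22,26,30-heptaen-1-yl]naphthalene-1,4-dione | CC(C)=CCC/C(C)=C/CC/C(C)=C/CC/C(C)=C/CC/C(C)=C/CC/C(C)=C/CC[C@H](C)CCC/C(C)=C/CC1=C(C)C(=O)c2ccccc2C1=O | target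

Total step count: 17 steps.
Longest linear sequence: 12 steps (steps 1, 2, 3, 6, 7, 9, 10, 11, 12, 13, 16 and 17, from (S)-citronellol).

Steps most likely to fail

Step 16. The carbometallation of the very lipophilic C38 alkyne may stall. In the coupling, methyl transfer from leftover Me3Al or reductive homocoupling of the benzylic chloride may outrun alkenyl transfer from aluminium to nickel. The fallback makes the same two bonds in separate, isolable stages with a change of metal. It sets out from alkyne 17, which is methylaluminated as before to alane 22 and quenched with I2 in THF at −30 °C to give the E-alkenyl iodide F1. Chloride 21 is treated with Zn dust and LiCl in THF to give the benzylzinc chloride F2. A Negishi coupling of F1 with F2 under Pd(PPh3)4 catalysis comes back to the route at dimethyl ether 23.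

Step 10. Two π-allyl reductions run in one flask. Hydride delivery to the internal allyl terminus, or syn/anti equilibration at either junction, would build up regio- and geometrical isomers that can no longer be separated at the C35 stage, and the second C–S cleavage may lag behind the first. The fallback removes the sulfones junction by junction. It sets out from hydroxy sulfone 8, which is reduced with PdCl2(dppp)/LiEt3BH to the C20 trienol F3; at this size isomers can still be removed on AgNO3-impregnated silica. Appel bromination gives the C20 allylic bromide F4, and alkylation of lithiated sulfone 11 with it gives the C35 mono-sulfone F5. A single palladium-catalysed hydride reduction of F5 comes back to the route at silyl ether 13.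

Step 6. The alkoxide–carbanion dianion may aggregate or precipitate at −78 °C, so that metalation is incomplete, protons are returned, or some O-alkylation occurs. The fallback masks the hydroxyl. It sets out from hydroxy sulfone 7, which with dihydropyran and pyridinium p-toluenesulfonate gives the tetrahydropyranyl ether F6. One equivalent of n-BuLi and bromide 4 then give the coupled tetrahydropyranyl ether F7. Pyridinium p-toluenesulfonate in MeOH cleaves the acetal while the tert-butyldiphenylsilyl ether stays, and the route is rejoined at 8.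

Further compounds
F1 | step 16 | (1E,6R,9E,13E,17E,21E,25E)-1-iodo-2,6,10,14,18,22,26,30-octamethylhentriaconta-1,9,13,17,21,25,29-heptaene | CC(C)=CCC/C(C)=C/CC/C(C)=C/CC/C(C)=C/CC/C(C)=C/CC/C(C)=C/CC[C@H](C)CCC/C(C)=C/I
F2 | step 16 | [(1,4-dimethoxy-3-methylnaphthalen-2-yl)methyl]zinc chloride | Cl[Zn]Cc1c(C)c(OC)c2ccccc2c1OC
F3 | step 10 | (2E,6E,10E,14S)-16-[(tert-butyldiphenylsilyl)oxy]-2,6,10,14-tetramethylhexadeca-2,6,10-trien-1-ol | OC/C(C)=C/CC/C(C)=C/CC/C(C)=C/CC[C@H](C)CCO[Si](c1ccccc1)(c1ccccc1)C(C)(C)C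
F4 | step 10 | tert-butyl{[(3S,6E,10E,14E)-16-bromo-3,7,11,15-tetramethylhexadeca-6,10,14-trien-1-yl]oxy}diphenylsilane | BrC/C(C)=C/CC/C(C)=C/CC/C(C)=C/CC[C@H](C)CCO[Si](c1ccccc1)(c1ccccc1)C(C)(C)C
F5 | step 10 | tert-butyl{[(3S,6E,10E,14E,18E,22E)-3,7,11,15,19,23,27-heptamethyl-17-(phenylsulfonyl)octacosa-6,10,14,18,22,26-hexaen-1-yl]oxy}diphenylsilane, epimers at the sulfone carbon | CC(C)=CCC/C(C)=C/CC/C(C)=C/C(S(=O)(=O)c1ccccc1)C/C(C)=C/CC/C(C)=C/CC/C(C)=C/CC[C@H](C)CCO[Si](c1ccccc1)(c1ccccc1)C(C)(C)C
F6 | step 6 | 2-{[(2E,6E)-2,6-dimethyl-8-(phenylsulfonyl)octa-2,6-dien-1-yl]oxy}tetrahydro-2H-pyran, racemic at the acetal carbon | O1CCCCC1OC/C(C)=C/CC/C(C)=C/CS(=O)(=O)c1ccccc1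
F7 | step 6 | tert-butyl{[(3S,6E,10E,14E)-3,7,11,15-tetramethyl-9-(phenylsulfonyl)-16-(tetrahydro-2H-pyran-2-yloxy)hexadeca-6,10,14-trien-1-yl]oxy}diphenylsilane, epimers at the sulfone and acetal carbons | O1CCCCC1OC/C(C)=C/CC/C(C)=C/C(S(=O)(=O)c1ccccc1)C/C(C)=C/CC[C@H](C)CCO[Si](c1ccccc1)(c1ccccc1)C(C)(C)C
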